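**Strategy.** Petrosin A is a meso dimer; each half has ring A (N–C4–C3–C2–C1–C10), ring B (N–C6–C7–C8–C9–C10) and a five-carbon chain from C9 to C1′. Both rings A are cut at C2–C3: the key step exploits that C2 is a carbonyl carbon on C1 and that C3, one CH2 (C4) from N, carries the methyl group. Bromine–lithium exchange on two N-(2-bromoallyl) groups and acylation by the Weinreb amides on C1 close both rings A as 3-methylene ketones. The precursor is a meso 16-membered macrocycle with two trans-2,3-disubstituted piperidines (rings B), made from a pyridinophane.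

Key step: step 10

Assumption: the two remote pyridine rings of 15 are reduced independently, so the heterochiral (meso-type) ring pair forms beside the homochiral pair and is separated in step 7; C1 is α to a carbonyl group from 15 to 25, is drawn with the target configuration from 17 on, and is finally settled in step 11.

Convention: primed labels belong to the second half; CIP descriptors refer to the atom labels of the first paragraph.

Step 1
Reactants: 1 3-bromo-2-methylpyridine; 2 5-bromopent-1-ene
Product: 4 3-bromo-2-(hex-5-en-1-yl)pyridine, via (3-bromopyridin-2-yl)methyllithium 3 (not isolated)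
Conditions: LiN(i-Pr)2 (1.05 equiv), THF, −78 °C; then 2, −78 → 0 °C
Reagents that add atoms: none
Why: The 2-methyl group is the most acidic site (picolyl anion delocalised onto the ring nitrogen) and its lithium derivative is alkylated by the primary bromide in an SN2 reaction (lateral lithiation–alkylation), the low temperature suppressing ring metalation next to bromine.

Step 2
Reactants: 5 3-chloro-2-methylpyridine; 2 5-bromopent-1-ene
Product: 7 3-chloro-2-(hex-5-en-1-yl)pyridine, via (3-chloropyridin-2-yl)methyllithium 6 (not isolated)
Conditions: LiN(i-Pr)2 (1.05 equiv), THF, −78 °C; then 2, −78 → 0 °C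
Reagents that add atoms: none
Why: The same lateral lithiation–alkylation as in step 1 (picolyl anion, SN2 at the primary bromide) gives the chloro analogue, whose C–Cl bond serves as the less reactive coupling site of the second pyridine.

Step 3
Reactants: 7 3-chloro-2-(hex-5-en-1-yl)pyridine; 4 3-bromo-2-(hex-5-en-1-yl)pyridine
Product: 9 3-chloro-2-{6-[2-(hex-5-en-1-yl)pyridin-3-yl]hexyl}pyridine, via B-[6-(3-chloropyridin-2-yl)hexyl]-9-BBN 8 (not isolated)
Conditions: 7, 9-BBN-H (1.1 equiv), THF, 0 °C → rt; aq. K3PO4 (3 equiv); then 4 (1.0 equiv), PdCl2(dppf) (5 mol %), DMF, 60 °C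
Reagents that add atoms: none
Why: Anti-Markovnikov hydroboration of the terminal alkene of 7 (its nitrogen, flanked by the 2-alkyl group and deactivated by chlorine, binds the hindered borane only weakly) is followed by B-alkyl Suzuki–Miyaura coupling at C3 of 4, because the dppf-ligated palladium catalyst inserts into the C–Br bond far faster than into any C–Cl bond present, while the alkene of 4 meets no B–H since residual borane is destroyed by the aqueous base before 4 is added.

Step 4
Reactants: 9 3-chloro-2-{6-[2-(hex-5-en-1-yl)pyridin-3-yl]hexyl}pyridine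
Product: 11 head-to-tail [6.6](2,3)pyridinophane, via B-alkyl-9-BBN derivative of the linear dimer 10 (not isolated)
Conditions: 9-BBN-H (1.3 equiv), THF, 0 °C → rt; then syringe-pump addition over 12 h to Pd(OAc)2 (10 mol %), SPhos (20 mol %), K3PO4 (3 equiv), THF/H2O (10:1), 65 °C, ≤ 2 mM
Reagents that add atoms: none
Why: Hydroboration of the remaining terminal alkene and intramolecular B-alkyl Suzuki–Miyaura coupling at the C3–Cl bond, which the electron-rich dialkylbiarylphosphine makes reactive toward oxidative addition, close the 16-membered ring of the preformed head-to-tail dimer (macrocyclization), slow addition keeping the borane dilute so that ring closure outruns chain growth.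

Step 5
Reactants: 11 head-to-tail [6.6](2,3)pyridinophane; 12 dimethyl carbonate
Product: 15 dimethyl pyridinophane-1,1′-dicarboxylate (C1 epimers), via 1,1′-dilithiated pyridinophane 13 (not isolated), via dilithium bis(ester enolate) 14 (not isolated)
Conditions: LiN(i-Pr)2 (4.5 equiv), THF, −78 → −20 °C; 12 (3 equiv), −78 → 0 °C; aq. NH4Cl
Reagents that add atoms: none
Why: Lateral lithiation takes place at the CH2 on pyridine C2 (C1), whose anion is delocalised onto nitrogen, in preference to the CH2 on C3, and Claisen-type C-acylation by dimethyl carbonate gives the esters, which the excess base at once converts into their enolates so that no second acylation occurs, the stereolabile C1 being immaterial at this stage.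

Step 6
Reactants: 15 dimethyl pyridinophane-1,1′-dicarboxylate
Product: 16 cis,cis-bis(piperidine) diester (9S,10R,9′R,10′S; C1 and C1′ unassigned)
Conditions: H2 (4 atm), PtO2 (10 mol %), AcOH, rt; basic aqueous work-up
Reagents that add atoms: none
Why: Heterogeneous hydrogenation of the pyridinium acetates delivers all ring hydrogens from the catalyst face (syn addition), so C9–H and C10–H should come out cis in each ring B while the esters are untouched, and because the two remote rings are reduced independently the heterochiral pair named here should form together with the homochiral pair.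

Step 7
Reactants: 16 cis,cis-bis(piperidine) diester
Product: 17 meso trans,trans-bis(piperidine) diester (1R,9S,10S,1′S,9′R,10′R)
Conditions: NaOMe (0.5 equiv), MeOH, reflux; SiO2 chromatography (or crystallisation of the dihydrochloride)
Reagents that add atoms: none
Why: Methoxide-mediated retro-aza-Michael opening of the N–C10 bond from the ester enolate and 6-exo-trig re-addition, with enolisation at C1, equilibrate C10 and C1 but not C9, which should move each ring B to the diequatorial trans-2,3 arrangement, after which the heterochiral (meso) diastereomer is separated from the homochiral one.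

Step 8
Reactants: 17 meso trans,trans-bis(piperidine) diester; 18 2,3-dibromoprop-1-ene
Product: 19 N,N′-bis(2-bromoprop-2-en-1-yl) derivative of 17
Conditions: 18 (2.4 equiv), K2CO3, MeCN, 50 °C
Reagents that add atoms: none
Why: SN2 N-alkylation of the secondary amines at the allylic C–Br bond (the vinylic C–Br bond is inert), the 2,3-disubstitution of the piperidines discouraging quaternisation.

Step 9
Reactants: 19 N,N′-bis(2-bromoprop-2-en-1-yl) diester
Product: 20 N,N′-bis(2-bromoprop-2-en-1-yl) bis(N-methoxy-N-methylamide) (1R,9S,10S,1′S,9′R,10′R)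
Conditions: MeNH(OMe)·HCl (6 equiv), i-PrMgCl (12 equiv), THF, −20 → 0 °C
Reagents that add atoms: N,O-dimethylhydroxylamine hydrochloride, CNOC.Cl
Why: Direct aminolysis of the methyl esters by the chloromagnesium amide of N,O-dimethylhydroxylamine, carried out after N-alkylation so that the nitrogen atoms are tertiary and no β-lactam can form from the β-amino esters, while i-PrMgCl does not exchange the vinylic bromides at this temperature.

Step 10
Reactants: 20 N,N′-bis(2-bromoprop-2-en-1-yl) bis(N-methoxy-N-methylamide)
Product: 23 bis(3-methylene) diketone (both rings A closed; 1R,9S,10S,1′S,9′R,10′R), via bis(2-lithioallyl) diamide 21 (not isolated), via dilithium bis(hemiaminal alkoxide) 22 (not isolated)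
Conditions: t-BuLi (4.4 equiv), THF, −90 → −70 °C; cannulated into cold 1 M HCl; brought to pH 8 and extracted (CH2Cl2) cold
Reagents that add atoms: none
Why: Each vinylic C–Br bond undergoes bromine–lithium exchange with t-BuLi (the second equivalent consumes the t-BuBr formed), and the 2-lithioallyl carbon C3 adds to the amide carbonyl C2 on C1 to give a lithium-chelated tetrahedral adduct that releases the ketone only in the acidic quench, so that neither over-addition nor base-induced chemistry of the enone can occur. The closest known reaction type is the Parham cyclization in its acylating form, that is, intramolecular acylation of an organolithium made by halogen–lithium exchange by an N-methoxy-N-methylamide. Each ring A (N–C4–C3–C2–C1–C10) is closed in the 6-exo-trig mode, the two closures being independent events at opposite ends of the 16-membered ring. No stereocentre is created: C2 ends as a trigonal ketone carbon, C3 stays trigonal, and C1, C9 and C10 are spectators. The step needs exchange to be faster than addition of t-BuLi to the amides and than removal of the C1–H; the intrinsically fast exchange at an sp2 C–Br bond at −90 °C, the α-branched and therefore shielded amide, and the tertiary, kinetically slow C1–H should secure this. Quenching into cold acid keeps the liberated N,O-dimethylhydroxylamine protonated, so that it cannot add to the exocyclic enones.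

Step 11
Reactants: 23 bis(3-methylene) diketone
Product: 25 petrosin A (1R,3R,9S,10S,1′S,3′S,9′R,10′R), via bis(lithium enolate) 24 (not isolated)
Conditions: LiBH(s-Bu)3 (2.05 equiv), THF, −78 °C (23 added to the hydride); then MeOH, NaOMe (0.2 equiv), 0 °C → rt; acid–base extraction
Reagents that add atoms: none
Why: The bulky hydride adds 1,4 to the unhindered exocyclic CH2 of each enone (conjugate reduction) and the enolates are protonated under equilibrating conditions (enolisation at C3 and C1), which should settle each trans-fused quinolizidinone with the C3 methyl equatorial and the C1 chain axial (H1 cis to H10), the arrangement that avoids the syn-pentane contact between the C1 chain and the equatorial C9 chain, that is, the target configuration.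

**Compound list**

1 | 3-bromo-2-methylpyridine | Cc1ncccc1Br | starting material
2 | 5-bromopent-1-ene | C=CCCCBr | starting material
3 | (3-bromopyridin-2-yl)methyllithium, formed in situ | [Li]Cc1ncccc1Br | intermediate
4 | 3-bromo-2-(hex-5-en-1-yl)pyridine | C=CCCCCc1ncccc1Br | intermediate
5 | 3-chloro-2-methylpyridine | Cc1ncccc1Cl | starting material
6 | (3-chloropyridin-2-yl)methyllithium, formed in situ | [Li]Cc1ncccc1Cl | intermediate
7 | 3-chloro-2-(hex-5-en-1-yl)pyridine | C=CCCCCc1ncccc1Cl | intermediate
8 | 3-chloro-2-[6-(9-borabicyclo[3.3.1]nonan-9-yl)hexyl]pyridine, formed in situ | Clc1cccnc1CCCCCCB1C2CCCC1CCC2 | intermediate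
9 | 3-chloro-2-{6-[2-(hex-5-en-1-yl)pyridin-3-yl]hexyl}pyridine (linear head-to-tail dimer) | C=CCCCCc1ncccc1CCCCCCc1ncccc1Cl | intermediate
10 | 9-BBN adduct of the terminal alkene of 9, formed in situ | Clc1cccnc1CCCCCCc1cccnc1CCCCCCB1C2CCCC1CCC2 | intermediate
11 | head-to-tail [6.6](2,3)pyridinophane: 16-membered ring, C2 of each pyridine joined by (CH2)6 to C3 of the other (achiral) | C1CCCCCc2cccnc2CCCCCCc2cccnc21 | intermediate
12 | dimethyl carbonate | COC(=O)OC | starting material
13 | 11 lithiated at both CH2 groups on pyridine C2 (C1 and C1′), formed in situ | [Li]C1CCCCCc2cccnc2C([Li])CCCCCc2cccnc21 | intermediate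
14 | dilithium bis(ester enolate) of 15, formed in situ | COC(O[Li])=C1CCCCCc2cccnc2C(=C(OC)O[Li])CCCCCc2cccnc21 | intermediate
15 | dimethyl diester of 11 with CO2Me on C1 and C1′ (C1 epimers, stereolabile, unassigned) | COC(=O)C1CCCCCc2cccnc2C(C(=O)OC)CCCCCc2cccnc21 | intermediate
16 | cis,cis-bis(piperidine) diester: both pyridines of 15 reduced, C9–H and C10–H cis in each ring B, heterochiral ring pair (9S,10R,9′R,10′S), C1 and C1′ unassigned | N1CCC[C@@H]2CCCCCC(C(=O)OC)[C@H]3NCCC[C@H]3CCCCCC(C(=O)OC)[C@H]12 | intermediate
17 | meso trans,trans-bis(piperidine) diester (1R,9S,10S,1′S,9′R,10′R): C9 chain and C10 substituent trans in each ring B | N1CCC[C@@H]2CCCCC[C@H](C(=O)OC)[C@@H]3NCCC[C@H]3CCCCC[C@@H](C(=O)OC)[C@@H]12 | intermediate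
18 | 2,3-dibromoprop-1-ene | C=C(Br)CBr | starting material
19 | N,N′-bis(2-bromoprop-2-en-1-yl) derivative of 17 (1R,9S,10S,1′S,9′R,10′R) | C=C(Br)CN1CCC[C@@H]2CCCCC[C@H](C(=O)OC)[C@@H]3N(CC(Br)=C)CCC[C@H]3CCCCC[C@@H](C(=O)OC)[C@@H]12 | intermediate
20 | macrocyclic bis[N-(2-bromoallyl)piperidine] bis(N-methoxy-N-methylamide) (1R,9S,10S,1′S,9′R,10′R), meso | C=C(Br)CN1CCC[C@@H]2CCCCC[C@H](C(=O)N(C)OC)[C@@H]3N(CC(Br)=C)CCC[C@H]3CCCCC[C@@H](C(=O)N(C)OC)[C@@H]12 | intermediate
21 | bis(2-lithioallyl) derivative of 20 (Li in place of each Br), formed in situ | [Li]C(=C)CN1CCC[C@@H]2CCCCC[C@H](C(=O)N(C)OC)[C@@H]3N(CC([Li])=C)CCC[C@H]3CCCCC[C@@H](C(=O)N(C)OC)[C@@H]12 | intermediate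
22 | dilithium bis(hemiaminal alkoxide): both rings A closed, C2 and C2′ bearing OLi and N(OMe)Me, formed in situ | C=C1CN2CCC[C@@H]3CCCCC[C@@H]4C(O[Li])(N(C)OC)C(=C)CN5CCC[C@@H](CCCCC[C@@H](C1(O[Li])N(C)OC)[C@H]32)[C@H]45 | intermediate
23 | bis(3-methylene) analogue of petrosin A (1R,9S,10S,1′S,9′R,10′R), meso | C=C1CN2CCC[C@@H]3CCCCC[C@@H]4C(=O)C(=C)CN5CCC[C@@H](CCCCC[C@@H](C1=O)[C@H]32)[C@H]45 | intermediate
24 | bis(lithium enolate) (C2=C3 and C2′=C3′, methyl on C3 and C3′), formed in situ | CC=1CN2CCC[C@@H]3CCCCC[C@@H]4C(O[Li])=C(C)CN5CCC[C@@H](CCCCC[C@@H](C=1O[Li])[C@H]32)[C@H]45 | intermediate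
25 | petrosin A (1R,3R,9S,10S,1′S,3′S,9′R,10′R), meso | C[C@@H]1CN2CCC[C@@H]3CCCCC[C@@H]4C(=O)[C@@H](C)CN5CCC[C@@H](CCCCC[C@@H](C1=O)[C@H]32)[C@H]45 | target

**Totals.** 11 steps; longest linear sequence 10 steps (steps 1 and 3 to 11, 1 → 25; step 2 is a one-step side branch).

**Steps most likely to fail**

1. Step 10. What may go wrong: proton transfer from C1–H to the vinyllithium, or attack of t-BuLi on an amide before exchange, so that one or both rings A stay open; addition of the released hydroxylamine to the enone during work-up. Fallback, from 20 back to 23: both amides of 20 are reduced with i-Bu2AlH (THF, −78 °C) to the bis-aldehyde F1. CrCl2 with catalytic NiCl2 in DMF converts the vinylic bromides into the non-basic bis(alkenylchromium) species F2, which adds to the aldehydes (Nozaki–Hiyama–Kishi reaction, again C3 to C2, 6-exo-trig) to give after work-up the bis(allylic alcohol) F3, whose carbinol configuration is irrelevant. Oxidation with Dess–Martin periodinane (NaHCO3, CH2Cl2) returns to 23.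

2. Step 4. What may go wrong: sluggish oxidative addition at the C–Cl bond under high dilution, so that loss of the borane or chain growth outruns ring closure. Fallback, from 4 back to 11, moves the ring closure to a C–Br bond. One portion of 4 is converted by copper-catalysed halogen exchange (CuI, NaI, trans-N,N′-dimethylcyclohexane-1,2-diamine, dioxane, 110 °C) into 2-(hex-5-en-1-yl)-3-iodopyridine F4. A second portion of 4 is hydroborated (9-BBN-H, 1.0 equiv) to B-[6-(3-bromopyridin-2-yl)hexyl]-9-BBN F5. This is coupled at room temperature with an excess of F4 (PdCl2(dppf), Cs2CO3, DMF/THF/H2O), where the C–I bond should react well before the C–Br bond, to give the linear bromo alkene 3-bromo-2-{6-[2-(hex-5-en-1-yl)pyridin-3-yl]hexyl}pyridine F6. Hydroboration gives its 9-BBN adduct F7, and closure at the C–Br bond (PdCl2(dppf), K3PO4, 65 °C, high dilution) should give 11.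

3. Step 7. What may go wrong: slow ring opening of the α-branched β-amino ester, leaving C10 unchanged, or co-elution of the heterochiral and homochiral ring pairs. Fallback, from 16 back to 25, postpones the inversion and the separation to the β-amino ketone stage. The mixture 16 is N-alkylated with 18 to the bis(2-bromoallyl) diester F8 and converted as in step 9 into the bis(N-methoxy-N-methylamide) F9. Exchange with t-BuLi gives the bis(2-lithioallyl) species F10 and the tetrahedral adduct F11, and acidic quench gives the C10-epimeric bis-enone F12. Conjugate reduction as in step 11 gives the bis(enolate) F13 and, on protonation, the diketone F14. Its β-amino ketone units should open and re-close at N–C10 more readily than the β-amino esters, so that prolonged NaOMe/MeOH equilibration inverts C10 together with C1 and C3. Compound 25 is then separated from the isomer derived from the homochiral ring pair, the rigid pentacycles being better differentiated than the flexible diamines.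

**Further compounds**

F1 | step 10 | bis-aldehyde from 20 (CHO on C1 and C1′; 1R,9S,10S,1′S,9′R,10′R) | C=C(Br)CN1CCC[C@@H]2CCCCC[C@H](C=O)[C@@H]3N(CC(Br)=C)CCC[C@H]3CCCCC[C@@H](C=O)[C@@H]12
F2 | step 10 | bis(alkenylchromium dichloride) species from F1, formed in situ | C=C([Cr](Cl)Cl)CN1CCC[C@@H]2CCCCC[C@H](C=O)[C@@H]3N(CC([Cr](Cl)Cl)=C)CCC[C@H]3CCCCC[C@@H](C=O)[C@@H]12
F3 | step 10 | bis(allylic alcohol): 23 with CH–OH in place of each C2 carbonyl (carbinol configuration unassigned) | C=C1CN2CCC[C@@H]3CCCCC[C@@H]4C(O)C(=C)CN5CCC[C@@H](CCCCC[C@@H](C1O)[C@H]32)[C@H]45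
F4 | step 4 | 2-(hex-5-en-1-yl)-3-iodopyridine | C=CCCCCc1ncccc1I
F5 | step 4 | 3-bromo-2-[6-(9-borabicyclo[3.3.1]nonan-9-yl)hexyl]pyridine, formed in situ | Brc1cccnc1CCCCCCB1C2CCCC1CCC2
F6 | step 4 | 3-bromo-2-{6-[2-(hex-5-en-1-yl)pyridin-3-yl]hexyl}pyridine (linear dimer) | C=CCCCCc1ncccc1CCCCCCc1ncccc1Br
F7 | step 4 | 9-BBN adduct of the terminal alkene of F6, formed in situ | Brc1cccnc1CCCCCCc1cccnc1CCCCCCB1C2CCCC1CCC2
F8 | step 7 | N,N′-bis(2-bromoprop-2-en-1-yl) derivative of 16 (9S,10R,9′R,10′S; C1 unassigned) | C=C(Br)CN1CCC[C@@H]2CCCCCC(C(=O)OC)[C@H]3N(CC(Br)=C)CCC[C@H]3CCCCCC(C(=O)OC)[C@H]12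
F9 | step 7 | bis(N-methoxy-N-methylamide) from F8 | C=C(Br)CN1CCC[C@@H]2CCCCCC(C(=O)N(C)OC)[C@H]3N(CC(Br)=C)CCC[C@H]3CCCCCC(C(=O)N(C)OC)[C@H]12
F10 | step 7 | bis(2-lithioallyl) derivative of F9, formed in situ | [Li]C(=C)CN1CCC[C@@H]2CCCCCC(C(=O)N(C)OC)[C@H]3N(CC([Li])=C)CCC[C@H]3CCCCCC(C(=O)N(C)OC)[C@H]12
F11 | step 7 | dilithium bis(hemiaminal alkoxide) of the C10-epimeric series, formed in situ | C=C1CN2CCC[C@@H]3CCCCCC4C(O[Li])(N(C)OC)C(=C)CN5CCC[C@@H](CCCCCC(C1(O[Li])N(C)OC)[C@@H]32)[C@@H]45
F12 | step 7 | C10,C10′-epimeric bis(3-methylene) diketone (9S,10R,9′R,10′S; C1 unassigned) | C=C1CN2CCC[C@@H]3CCCCCC4C(=O)C(=C)CN5CCC[C@@H](CCCCCC(C1=O)[C@@H]32)[C@@H]45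
F13 | step 7 | bis(lithium enolate) from F12, formed in situ | CC=1CN2CCC[C@@H]3CCCCCC4C(O[Li])=C(C)CN5CCC[C@@H](CCCCCC(C=1O[Li])[C@@H]32)[C@@H]45
F14 | step 7 | C10,C10′-epimeric diketone before equilibration (9S,10R,9′R,10′S; C1 and C3 unassigned) | CC1CN2CCC[C@@H]3CCCCCC4C(=O)C(C)CN5CCC[C@@H](CCCCCC(C1=O)[C@@H]32)[C@@H]45
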